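With the ring numbered C1 (OAc), C2 (OBz), C3=C4, C5 (OH) and C6 (tertiary OH carrying C7H2OBz), everything rests on cutting the C1–C6 bond. The feature exploited is the cis C1/C6 glycol of the cyclohexene ring, which stands opposite to both allylic oxygens at C2 and C5. One SmI2 aldehyde–ketone coupling makes that bond, closes the carbocycle and sets C1 and C6. Its substrate is an open (Z)-hept-3-ene chain: C1 aldehyde, C6 ketone, 4-methoxybenzyl ethers at C2 and C7, a silyl ether at C5. It is built from an alkyne (C1–C4, chiral pool) and an N-methoxy amide (C5–C7), with C5 set by catalytic ynone reduction.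

Key step: step 13

Remark on the chemistry: the C6 carbinol centre of the open chain is erased in step 12. Its configuration (S, from methyl (S)-glycidate) is chosen only to keep every intermediate a single diastereomer and to let the Felkin–Anh bias of the ynone support the catalyst in step 8. Locants C1–C7 are those of the overview; PMB = 4-methoxybenzyl, TBS = tert-butyldimethylsilyl, TES = triethylsilyl.

Step 1
Reactants: 1 (S)-2,2-dimethyl-1,3-dioxolane-4-carbaldehyde
Product: 2 (R)-4-ethynyl-2,2-dimethyl-1,3-dioxolane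
Conditions: dimethyl (1-diazo-2-oxopropyl)phosphonate, K2CO3, MeOH, 0 °C → rt
Reagents that add atoms: dimethyl (1-diazo-2-oxopropyl)phosphonate, COP(=O)(OC)C(=[N+]=[N-])C(C)=O
Why: The Ohira–Bestmann (Seyferth–Gilbert) homologation turns the aldehyde into the terminal alkyne (C3≡C4) under mild carbonate conditions that should leave the α-oxygenated centre, the future C2, untouched.

Step 2
Reactants: 2 (R)-4-ethynyl-2,2-dimethyl-1,3-dioxolane
Product: 4 (4R)-4-ethynyl-2-(4-methoxyphenyl)-1,3-dioxolane as both acetal epimers, via (R)-but-3-yne-1,2-diol 3 (not isolated)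
Conditions: TsOH·H2O (cat.), MeOH, rt, then evaporation; 4-MeOC6H4CH(OMe)2, CSA (cat.), CH2Cl2, rt
Reagents that add atoms: 4-methoxybenzaldehyde dimethyl acetal, COc1ccc(cc1)C(OC)OC
Why: In this acid-catalysed transacetalisation, methanolysis frees the water-soluble diol, which is not isolated, and the aryl acetal closes on it without involving C2, both acetal epimers serving equally in step 3.

Step 3
Reactants: 4 (4R)-4-ethynyl-2-(4-methoxyphenyl)-1,3-dioxolane
Product: 5 (R)-2-[(4-methoxybenzyl)oxy]but-3-yn-1-ol (C1–C4 fragment)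
Conditions: i-Bu2AlH (3 equiv), CH2Cl2, −78 → 0 °C; aq. potassium sodium tartrate
Reagents that add atoms: none
Why: In this regioselective reductive opening of a 4-methoxybenzylidene acetal, aluminium binds the less hindered and more basic primary oxygen, so hydride delivery should leave the PMB ether on the propargylic C2 oxygen and free C1–OH, while hydroalumination of the alkyne is slow at this temperature.

Step 4
Reactants: 6 methyl (S)-oxirane-2-carboxylate (methyl (S)-glycidate)
Product: 7 methyl (S)-2-hydroxy-3-[(4-methoxybenzyl)oxy]propanoate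
Conditions: 4-MeOC6H4CH2OH (2 equiv), Mg(ClO4)2 (0.25 equiv), neat, 50 °C
Reagents that add atoms: 4-methoxybenzyl alcohol, COc1ccc(CO)cc1
Why: Lewis-acid-catalysed SN2 alcoholysis of a glycidic ester occurs at the unsubstituted carbon (C7) remote from the ester, which gives the C7 ether and a free C6–OH in one operation with C6 retained.

Step 5
Reactants: 7 methyl (S)-2-hydroxy-3-[(4-methoxybenzyl)oxy]propanoate
Product: 8 methyl (S)-3-[(4-methoxybenzyl)oxy]-2-(triethylsilyloxy)propanoate
Conditions: TESCl, imidazole, CH2Cl2, 0 °C → rt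
Reagents that add atoms: chlorotriethylsilane, CC[Si](Cl)(CC)CC
Why: Standard imidazole-promoted silylation masks C6–OH with a group that is stable to organolithium reagents and is later lost under milder acid than a secondary TBS ether.

Step 6
Reactants: 8 methyl (S)-3-[(4-methoxybenzyl)oxy]-2-(triethylsilyloxy)propanoate
Product: 9 (S)-N-methoxy-3-[(4-methoxybenzyl)oxy]-N-methyl-2-(triethylsilyloxy)propanamide (C5–C7 fragment)
Conditions: MeNHOMe·HCl (1.5 equiv), i-PrMgCl (3 equiv), THF, −20 °C
Reagents that add atoms: N,O-dimethylhydroxylamine hydrochloride, CNOC.Cl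
Why: Weinreb amide formation by aminolysis of the ester with the magnesium amide is fast at low temperature, where neither the silyl ether nor the β-alkoxy group should be disturbed.

Step 7
Reactants: 5 (R)-2-[(4-methoxybenzyl)oxy]but-3-yn-1-ol; 9 (S)-N-methoxy-3-[(4-methoxybenzyl)oxy]-N-methyl-2-(triethylsilyloxy)propanamide
Product: 11 (2S,6R)-7-hydroxy-1,6-bis[(4-methoxybenzyl)oxy]-2-(triethylsilyloxy)hept-4-yn-3-one, via dilithio alkynide 10 (not isolated)
Conditions: 5, n-BuLi (2.0 equiv per 5), THF, −78 → −40 °C; then 9, −78 → −20 °C; cold aq. NH4Cl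
Reagents that add atoms: n-butyllithium, [Li]CCCC (lithium atoms of 10)
Why: In this Weinreb ketone synthesis only the acetylide carbon of the two anionic sites of 10 is acylated, and the N-methoxy amide accepts a single nucleophile, so the C4–C5 bond forms without a protecting step for C1–OH.

Step 8
Reactants: 11 (2S,6R)-7-hydroxy-1,6-bis[(4-methoxybenzyl)oxy]-2-(triethylsilyloxy)hept-4-yn-3-one
Product: 12 (2R,5S,6S)-2,7-bis[(4-methoxybenzyl)oxy]-6-(triethylsilyloxy)hept-3-yne-1,5-diol
Conditions: Ru[(R,R)-TsNCHPhCHPhNH](p-cymene) (2 mol %), i-PrOH, rt, no added base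
Reagents that add atoms: none
Why: In the Noyori asymmetric transfer hydrogenation of an ynone, the (R,R)-catalyst, which reads the alkyne as the unsaturated group, should deliver hydride to the face giving 5S; the Felkin–Anh preference of the (6S)-silyloxy ketone (syn product) points the same way, and base-free conditions avoid silyl migration and β-elimination.

Step 9
Reactants: 12 (2R,5S,6S)-2,7-bis[(4-methoxybenzyl)oxy]-6-(triethylsilyloxy)hept-3-yne-1,5-diol
Product: 13 (2R,5S,6S)-1,5-bis(tert-butyldimethylsilyloxy)-2,7-bis[(4-methoxybenzyl)oxy]-6-(triethylsilyloxy)hept-3-yne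
Conditions: TBSOTf (2.5 equiv), 2,6-lutidine, CH2Cl2, −78 → 0 °C
Reagents that add atoms: tert-butyldimethylsilyl triflate, CC(C)(C)[Si](C)(C)OS(=O)(=O)C(F)(F)F
Why: Silylation with the triflate and a hindered base covers the primary C1–OH and the crowded C5–OH in one operation without generating an alkoxide that could move the TES group.

Step 10
Reactants: 13 (2R,5S,6S)-1,5-bis(tert-butyldimethylsilyloxy)-2,7-bis[(4-methoxybenzyl)oxy]-6-(triethylsilyloxy)hept-3-yne
Product: 14 (2R,5S,6S)-5-(tert-butyldimethylsilyloxy)-2,7-bis[(4-methoxybenzyl)oxy]hept-3-yne-1,6-diol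
Conditions: CSA (0.1 equiv), MeOH/CH2Cl2 1:1, 0 °C
Reagents that add atoms: none
Why: Acid-catalysed methanolysis of silyl ethers follows accessibility, so the primary C1 TBS ether and the small C6 TES ether should be lost while the secondary, electron-poor propargylic C5 TBS ether stays, and the acidic medium offers no alkoxide to carry silicon from O5 to O6.

Step 11
Reactants: 14 (2R,5S,6S)-5-(tert-butyldimethylsilyloxy)-2,7-bis[(4-methoxybenzyl)oxy]hept-3-yne-1,6-diol
Product: 15 (2R,3Z,5S,6S)-5-(tert-butyldimethylsilyloxy)-2,7-bis[(4-methoxybenzyl)oxy]hept-3-ene-1,6-diol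
Conditions: H2 (1 atm), Pd/CaCO3 poisoned with Pb(OAc)2, quinoline, EtOAc, rt
Reagents that add atoms: none
Why: In this Lindlar-type semihydrogenation, syn delivery of hydrogen on the poisoned palladium surface should give only the Z C3=C4 alkene, and PMB ethers and allylic C–O bonds are not hydrogenolysed under these conditions.

Step 12
Reactants: 15 (2R,3Z,5S,6S)-5-(tert-butyldimethylsilyloxy)-2,7-bis[(4-methoxybenzyl)oxy]hept-3-ene-1,6-diol
Product: 16 (2R,3Z,5S)-5-(tert-butyldimethylsilyloxy)-2,7-bis[(4-methoxybenzyl)oxy]-6-oxohept-3-enal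
Conditions: Dess–Martin periodinane (3 equiv, one portion), NaHCO3, CH2Cl2, 0 °C → rt; short filtration, used at once
Reagents that add atoms: none
Why: The Dess–Martin oxidation converts both alcohols under buffered, amine-free conditions, which protects the doubly activated (allylic and α-carbonyl) centres C2 and C5 against enolisation, and the excess of oxidant should consume C6–OH before it can add to the new aldehyde.

Step 13
Reactants: 16 (2R,3Z,5S)-5-(tert-butyldimethylsilyloxy)-2,7-bis[(4-methoxybenzyl)oxy]-6-oxohept-3-enal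
Product: 17 cyclohexene cis-1,6-diol (1S,2R,5S,6S in overview numbering) with C2–OPMB, C5–OTBS and C6–CH2OPMB
Conditions: SmI2 (0.1 M in THF, 3 equiv), t-BuOH (3 equiv), THF, −78 → −40 °C, slow addition of 16, no HMPA
Reagents that add atoms: none
Why: Divalent samarium gives one electron to the C1 aldehyde, the more easily reduced carbonyl; the resulting ketyl carbon attacks the C6 ketone held by the same oxophilic metal centre, and a second electron plus t-BuOH complete the glycol. The closest known reaction type is the SmI2 pinacol carbocyclisation of carbohydrate-derived dialdehydes and keto-aldehydes, which also accepts ketone partners that end as tertiary carbinols. The single ring, the cyclohexene, closes in a 6-exo-trig mode (C1 onto C6, carbonyl oxygen outside the ring), and the Z C3=C4 bond keeps both chain ends on one side so that little entropy is lost. The relative configuration of C1 and C6 is fixed by the samarium bridge between the two oxygens, which permits only the cis-glycol. Their absolute sense is fixed by C2 and C5: both ether oxygens lie on one face of the nascent ring, and steric and dipole repulsion send the metal-bound oxygens to the other face, a matched case that should give 1S and the C6 configuration of the target. The step needs coupling to outrun loss of the α-oxygen substituents and plain carbonyl reduction, which is secured by ethers in place of esters at C2, C5 and C7, by −78 °C, by the absence of HMPA and by slow addition of 16 to excess reagent.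

Step 14
Reactants: 17 cyclohexene cis-1,6-diol
Product: 18 C1 acetate of 17 (1S,2R,5S,6S), tertiary C6–OH free
Conditions: Ac2O (1.5 equiv), pyridine, DMAP (cat.), CH2Cl2, 0 °C
Reagents that add atoms: acetic anhydride, CC(=O)OC(C)=O
Why: Nucleophile-catalysed acylation distinguishes the secondary C1–OH from the tertiary, neopentyl-type C6–OH, which should remain free under these mild conditions.

Step 15
Reactants: 18 C1 acetate
Product: 19 C1 acetate with free C2–OH, C6–OH and C7–OH and C5–OTBS (1S,2R,5S,6S)
Conditions: DDQ (3 equiv), CH2Cl2/pH 7 phosphate buffer 10:1, 0 °C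
Reagents that add atoms: none
Why: Oxidative PMB cleavage proceeds by hydride abstraction from the electron-rich benzylic positions and hydrolysis of the oxocarbenium ions, and the buffered two-phase medium should spare the acetate, the silyl ether and the alkene and keep acyl migration slow.

Step 16
Reactants: 19 triol acetate
Product: 20 C1 acetate C2,C7-dibenzoate with C5–OTBS and free C6–OH (1S,2R,5S,6S)
Conditions: BzCl (3 equiv), pyridine, CH2Cl2, 0 °C → rt, directly after step 15
Reagents that add atoms: benzoyl chloride, O=C(Cl)c1ccccc1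
Why: Pyridine-mediated benzoylation takes the primary C7–OH and the secondary allylic C2–OH, whereas the tertiary C6–OH is too hindered to react.

Step 17
Reactants: 20 silylated triester
Product: 21 HY-N2634 (1S,2R,5S,6R)
Conditions: HF·pyridine, pyridine, THF, 0 °C → rt (polyethylene vessel)
Reagents that add atoms: none
Why: Fluoride-driven desilylation in a weakly acidic medium frees C5–OH without forming an alkoxide, so the three esters should neither migrate nor cleave.

Compound list
1 | (S)-2,2-dimethyl-1,3-dioxolane-4-carbaldehyde | CC1(C)OC[C@@H](C=O)O1 | starting material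
2 | (R)-4-ethynyl-2,2-dimethyl-1,3-dioxolane | CC1(C)OC[C@@H](C#C)O1 | intermediate
3 | (R)-but-3-yne-1,2-diol (not isolated) | OC[C@H](O)C#C | intermediate
4 | (4R)-4-ethynyl-2-(4-methoxyphenyl)-1,3-dioxolane, both acetal epimers | COc1ccc(cc1)C1OC[C@@H](C#C)O1 | intermediate
5 | (R)-2-[(4-methoxybenzyl)oxy]but-3-yn-1-ol | OC[C@H](OCc1ccc(OC)cc1)C#C | intermediate
6 | methyl (S)-oxirane-2-carboxylate | COC(=O)[C@@H]1CO1 | starting material
7 | methyl (S)-2-hydroxy-3-[(4-methoxybenzyl)oxy]propanoate | COC(=O)[C@@H](O)COCc1ccc(OC)cc1 | intermediate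
8 | methyl (S)-3-[(4-methoxybenzyl)oxy]-2-(triethylsilyloxy)propanoate | COC(=O)[C@@H](O[Si](CC)(CC)CC)COCc1ccc(OC)cc1 | intermediate
9 | (S)-N-methoxy-3-[(4-methoxybenzyl)oxy]-N-methyl-2-(triethylsilyloxy)propanamide | CON(C)C(=O)[C@@H](O[Si](CC)(CC)CC)COCc1ccc(OC)cc1 | intermediate
10 | dilithio alkoxide–alkynide of 5 (not isolated) | [Li]OC[C@H](OCc1ccc(OC)cc1)C#C[Li] | intermediate
11 | (2S,6R)-7-hydroxy-1,6-bis[(4-methoxybenzyl)oxy]-2-(triethylsilyloxy)hept-4-yn-3-one | OC[C@H](OCc1ccc(OC)cc1)C#CC(=O)[C@@H](O[Si](CC)(CC)CC)COCc1ccc(OC)cc1 | intermediate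
12 | (2R,5S,6S)-2,7-bis[(4-methoxybenzyl)oxy]-6-(triethylsilyloxy)hept-3-yne-1,5-diol | OC[C@H](OCc1ccc(OC)cc1)C#C[C@H](O)[C@@H](O[Si](CC)(CC)CC)COCc1ccc(OC)cc1 | intermediate
13 | (2R,5S,6S)-1,5-bis(tert-butyldimethylsilyloxy)-2,7-bis[(4-methoxybenzyl)oxy]-6-(triethylsilyloxy)hept-3-yne | CC(C)(C)[Si](C)(C)OC[C@H](OCc1ccc(OC)cc1)C#C[C@H](O[Si](C)(C)C(C)(C)C)[C@@H](O[Si](CC)(CC)CC)COCc1ccc(OC)cc1 | intermediate
14 | (2R,5S,6S)-5-(tert-butyldimethylsilyloxy)-2,7-bis[(4-methoxybenzyl)oxy]hept-3-yne-1,6-diol | OC[C@H](OCc1ccc(OC)cc1)C#C[C@H](O[Si](C)(C)C(C)(C)C)[C@@H](O)COCc1ccc(OC)cc1 | intermediate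
15 | (2R,3Z,5S,6S)-5-(tert-butyldimethylsilyloxy)-2,7-bis[(4-methoxybenzyl)oxy]hept-3-ene-1,6-diol | OC[C@H](OCc1ccc(OC)cc1)/C=C\[C@H](O[Si](C)(C)C(C)(C)C)[C@@H](O)COCc1ccc(OC)cc1 | intermediate
16 | (2R,3Z,5S)-5-(tert-butyldimethylsilyloxy)-2,7-bis[(4-methoxybenzyl)oxy]-6-oxohept-3-enal | O=C[C@H](OCc1ccc(OC)cc1)/C=C\[C@H](O[Si](C)(C)C(C)(C)C)C(=O)COCc1ccc(OC)cc1 | intermediate
17 | cyclohexene cis-1,6-diol, C2–OPMB, C5–OTBS, C6–CH2OPMB (1S,2R,5S,6S) | O[C@H]1[C@H](OCc2ccc(OC)cc2)C=C[C@H](O[Si](C)(C)C(C)(C)C)[C@]1(O)COCc1ccc(OC)cc1 | intermediate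
18 | C1 acetate of 17 | CC(=O)O[C@H]1[C@H](OCc2ccc(OC)cc2)C=C[C@H](O[Si](C)(C)C(C)(C)C)[C@]1(O)COCc1ccc(OC)cc1 | intermediate
19 | C1 acetate, C2/C6/C7 triol, C5–OTBS | CC(=O)O[C@H]1[C@H](O)C=C[C@H](O[Si](C)(C)C(C)(C)C)[C@]1(O)CO | intermediate
20 | C1 acetate, C2 and C7 benzoates, C5–OTBS, C6–OH | CC(=O)O[C@H]1[C@H](OC(=O)c2ccccc2)C=C[C@H](O[Si](C)(C)C(C)(C)C)[C@]1(O)COC(=O)c1ccccc1 | intermediate
21 | HY-N2634 | CC(=O)O[C@H]1[C@H](OC(=O)c2ccccc2)C=C[C@H](O)[C@]1(O)COC(=O)c1ccccc1 | target

Total step count: 17. Longest linear sequence: 14 (steps 1–3 and 7–17).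

Steps most likely to fail

1. Step 13.
- What may go wrong: over-reduction of a ketyl to a carbanion followed by expulsion of the neighbouring ether oxygen; reduction of the carbonyls without C–C coupling; drift of the C3=C4 bond into conjugation on the Lewis-acidic trivalent samarium; incomplete facial control.
- Fallback (sets out from 16, comes back at 17): electron transfer is given up in favour of a neutral radical chain, the organotin-hydride pinacol cyclisation known for 1,6-keto-aldehydes. With Bu3SnH and AIBN in benzene at 80 °C a stannyl radical adds to the aldehyde oxygen. The O-stannyl ketyl closes on C6 and the new oxygen radical takes hydrogen from Bu3SnH. This should give the C1 O-tributylstannyl ether of the cis-diol F1, and aqueous KF then frees 17.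
- No carbanion can form on this path, so β-elimination of the ethers is excluded. Reversible stannyl addition to the alkene does no harm, because only the Z chain can cyclise.

2. Step 12.
- What may go wrong: addition of the still unoxidised C6–OH to the freshly formed aldehyde and oxidation of the resulting seven-membered lactol; enolisation at C2 or C5 with epimerisation; movement of the double bond into conjugation during work-up.
- Fallback (sets out from 13, comes back at 16): the two carbonyls are unmasked one after the other instead of together. Semihydrogenation of 13 over Pd/CaCO3–Pb(OAc)2 gives the fully silylated (Z)-alkene F2. PPTS in MeOH at 0 °C removes only the TES group and gives the C6 alcohol F3. Dess–Martin oxidation gives the C6 ketone F4, in which C1 is still silylated so that no lactol can arise. Pyridine-buffered HF·pyridine cleaves the primary silyl ether to the hydroxy ketone F5. TEMPO/PhI(OAc)2, which is neutral and selective for primary alcohols, then delivers 16.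

3. Step 15.
- What may go wrong: wandering of the C1 acetyl group to the newly freed C2 or C7 hydroxyl before benzoylation; capture of the oxidised benzylic cation by the tertiary C6–OH instead of water; over-oxidation of the freed allylic alcohol.
- Fallback (sets out from 17, comes back at 20): the acetate is introduced last. TESCl and imidazole in DMF silylate the secondary C1–OH of 17 to the C1 triethylsilyl ether F6. DDQ under the conditions of step 15 gives the C2,C6,C7-triol F7. BzCl in pyridine gives the dibenzoate F8. PPTS in MeOH removes the TES group in the presence of the TBS ether to give the C1 alcohol F9, and Ac2O/pyridine/DMAP acetylates it to 20.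

Further compounds
F1 | step 13 | C1 O-tributylstannyl ether of 17 | CCCC[Sn](CCCC)(CCCC)O[C@H]1[C@H](OCc2ccc(OC)cc2)C=C[C@H](O[Si](C)(C)C(C)(C)C)[C@]1(O)COCc1ccc(OC)cc1
F2 | step 12 | (2R,3Z,5S,6S)-1,5-bis(tert-butyldimethylsilyloxy)-2,7-bis[(4-methoxybenzyl)oxy]-6-(triethylsilyloxy)hept-3-ene | CC(C)(C)[Si](C)(C)OC[C@H](OCc1ccc(OC)cc1)/C=C\[C@H](O[Si](C)(C)C(C)(C)C)[C@@H](O[Si](CC)(CC)CC)COCc1ccc(OC)cc1
F3 | step 12 | C6 alcohol, C1 and C5 TBS ethers, (Z)-alkene | CC(C)(C)[Si](C)(C)OC[C@H](OCc1ccc(OC)cc1)/C=C\[C@H](O[Si](C)(C)C(C)(C)C)[C@@H](O)COCc1ccc(OC)cc1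
F4 | step 12 | C6 ketone, C1 and C5 TBS ethers, (Z)-alkene | CC(C)(C)[Si](C)(C)OC[C@H](OCc1ccc(OC)cc1)/C=C\[C@H](O[Si](C)(C)C(C)(C)C)C(=O)COCc1ccc(OC)cc1
F5 | step 12 | C1 alcohol C6 ketone, C5 TBS ether, (Z)-alkene | OC[C@H](OCc1ccc(OC)cc1)/C=C\[C@H](O[Si](C)(C)C(C)(C)C)C(=O)COCc1ccc(OC)cc1
F6 | step 15 | C1 triethylsilyl ether of 17 | CC[Si](CC)(CC)O[C@H]1[C@H](OCc2ccc(OC)cc2)C=C[C@H](O[Si](C)(C)C(C)(C)C)[C@]1(O)COCc1ccc(OC)cc1
F7 | step 15 | C1–OTES, C5–OTBS, C2/C6/C7 triol | CC[Si](CC)(CC)O[C@H]1[C@H](O)C=C[C@H](O[Si](C)(C)C(C)(C)C)[C@]1(O)CO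
F8 | step 15 | C1–OTES, C5–OTBS, C2 and C7 benzoates | CC[Si](CC)(CC)O[C@H]1[C@H](OC(=O)c2ccccc2)C=C[C@H](O[Si](C)(C)C(C)(C)C)[C@]1(O)COC(=O)c1ccccc1
F9 | step 15 | C1–OH, C5–OTBS, C2 and C7 benzoates | O[C@H]1[C@H](OC(=O)c2ccccc2)C=C[C@H](O[Si](C)(C)C(C)(C)C)[C@]1(O)COC(=O)c1ccccc1
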